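Late times came first at the meeting: the first member argued that the last interval of a run, from 10 min to 19 min, stands well clear of the slow first readings. She proposed dividing the rate there by c(substrate), taken as charge minus target made. This gave 0.0506 min⁻¹ in the oak run, and the meeting named it the late specific rate, a pseudo-first-order constant read over that interval.

| setting | oak | alder | ash | maple | cedar |
|---|---|---|---|---|---|
| substrate | 0.300 M | 0.150 M | 0.900 M | 0.300 M | 0.300 M |
| partner | 0.900 M | 0.750 M | 0.900 M | 0.900 M | 0.900 M |
| catalyst | 0.00300 M | 0.00300 M | 0.00300 M | 0.00600 M | 0.00300 M |
| target |  |  |  |  | 0.0900 M |
| time |  |  |  |  | 19 min |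

| run | time / min | [target] / M |
|---|---|---|
| oak run | 0.76 | 0.0044 |
| oak run | 1.4 | 0.0120 |
| oak run | 2.8 | 0.0306 |
| oak run | 5.2 | 0.0614 |
| oak run | 10 | 0.1119 |
| oak run | 19 | 0.1807 |
| alder run | 0.76 | 0.0025 |
| alder run | 1.4 | 0.0054 |
| alder run | 2.8 | 0.0171 |
| alder run | 5.2 | 0.0315 |
| alder run | 10 | 0.0577 |
| alder run | 19 | 0.0926 |
| ash run | 0.76 | 0.0118 |
| ash run | 1.4 | 0.0322 |
| ash run | 2.8 | 0.0791 |
| ash run | 5.2 | 0.1580 |
| ash run | 10 | 0.2907 |
| ash run | 19 | 0.4493 |
| maple run | 0.76 | 0.0094 |
| maple run | 1.4 | 0.0229 |
| maple run | 2.8 | 0.0570 |
| maple run | 5.2 | 0.1097 |
| maple run | 10 | 0.1840 |
| maple run | 19 | 0.2537 |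

(readings scatter by 9 × 10⁻⁴ M)

- Overall: substrate + partner -> target, with catalyst as catalyst.
- Constant volume, constant temperature.
- What is held in complexes is read along with the free species.
- An order is taken over about fifteen percent of the charge, up and down.
- A share of target counts the target that was charged too.

* the exponent of [partner] in the starting rate at the charge of the oak run (at the point where two percent of the substrate have become target)
* the exponent of [substrate] in the starting rate at the charge of the oak run (at the point where two percent of the substrate have become target) (one fixed amount of target, the same in the runs compared)
* the alder run starts with 0.150 M less of substrate and of partner than the oak run, and with no target. Compared where both hold the same amount of substrate, once fifteen percent of what the alder run was charged with has turned into target, is the alder run faster, slower or alike (within a tenth)?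
* target in the cedar run at 19 min, as a share of the substrate charged

The second member objected that target might drag on the rate, since at 10 min the oak run holds twice the target of the alder run. She asked for the same quantity in the alder run, 0.0528 min⁻¹, and for one specific rate to be divided by the other so that time drops out, which gave 1.04. The minute-taker's own reckoning took that ratio as one within a tenth, read in the late interval and carried to the asked point, so the alder run should be alike. The cedar run has the charge of the oak run plus 0.0900 M of target, so, with target taken as no drag on the strength of that ratio, the minute-taker expected it to make the 0.1807 M that the oak run made by 19 min and to stand at 90.2 %.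

The forecast, lower than that share, gave 0.3 for the partner, 0.88 for the substrate, alike and 89 %, holding that “there is little product inhibition or catalyst death”.

The simulation gives 0.047 for the partner, 0.67 for the substrate, alike with a ratio of 1.0, and 90.0 % for the cedar run.

    active catalyst + substrate → catalyst-substrate complex (18.30 M⁻¹ min⁻¹)
    catalyst-substrate complex + partner → target + active catalyst (86.40 M⁻¹ min⁻¹)
    2 partner → lost reagent (0.04818 M⁻¹ min⁻¹)
    catalyst → active catalyst (1.428 min⁻¹)

At 0.0506 min⁻¹, the 0.180 M made in the cedar run corresponds to 18.1 min of its 19 min. In the maple run, with twice the catalyst of the oak run, a doubled specific rate puts the target made at half the substrate charged by 6.85 min, and the maple run takes 7.51 min. Where the maple run and the oak run have made the same early amount of target, the maple run goes at 1.6 times the rate of the oak run, because of the slowness of the step from catalyst to active catalyst: the apparent order in catalyst is 0.71, and without that slowness it is 1.0.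

The readings were computed with constants of no real substance, and the scatter is random.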